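**Plan**
- Retrosynthesis: the lactol OH and the ring B phenol are traced back to an (R)-1-phenylethyl acetal and a benzyl ether. Ring C is then cut at the diaryl ether bond (ring A oxygen to ring B carbon) and at the depside ester C(=O)–O bond.
- Ring A is cut at three C–C bonds: both bonds of the oxygen-bearing carbon next to the carboxyl carbon, and the bond from the methoxy carbon to the ring CH. This is possible because in ring A the ether-oxygen carbon and the methoxy carbon are meta, with the formyl carbon between them and the carboxyl carbon on the other side; a vinylketene carbonyl and an alkoxyalkyne leave exactly this pattern.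
- Forward: ring A by benzannulation (steps 1–6); rings B and D as a bromo-hydroxyphthalide from 3,5-dimethoxybenzaldehyde (steps 7–11); ester union, then ring C by intramolecular Ullmann etherification (steps 12–14); formyl and lactol release (steps 15–16).
- Stereochemistry: the single stereocentre (lactol carbon, S) comes from separating the two acetal diastereomers formed with (R)-1-phenylethanol. It is carried as that acetal and set free by hydrogenolysis of the benzylic C–O bond, which breaks no bond at the stereocentre.

Key step: step 5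

Assumption: the lactol carbon of a 3-hydroxyphthalide can epimerise by ring–chain tautomerism in protic, acidic or basic media, so it is kept as an acetal until the last step and the final product must be handled cold and neutral.

**Step 1**
Reactants: 1 butane-2,3-dione; 2 benzyl (triphenylphosphoranylidene)acetate
Product: 3 benzyl (E)-3-methyl-4-oxopent-2-enoate
Conditions: 1 (3 equiv), CH2Cl2, 0 °C → rt
Reagents that add atoms: none
Why: Wittig olefination of one carbonyl of the symmetrical 1,2-diketone with a stabilised ylide should give the E enoate (ester trans to acetyl) under thermodynamic control, and the excess of 1 suppresses a second olefination.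

**Step 2**
Reactants: 3 benzyl (E)-3-methyl-4-oxopent-2-enoate
Product: 5 benzyl (E)-5-diazo-3-methyl-4-oxopent-2-enoate, via trifluoroacetyl diketone 4 (not isolated)
Conditions: LiN(SiMe3)2, THF, –78 °C; CF3CO2CH2CF3; 5% HCl work-up; then MsN3, Et3N, H2O, MeCN, rt
Reagents that add atoms: methanesulfonyl azide, CS(=O)(=O)N=[N+]=[N-]
Why: Detrifluoroacetylative diazo transfer (a Regitz-type transfer to an activated ketone): kinetic enolisation at the acetyl methyl, C-trifluoroacetylation to 4 and cleavage by the sulfonyl azide install the diazo group without diazomethane, which would add as a 1,3-dipole to the doubly activated alkene of an acid chloride.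

**Step 3**
Reactants: 6 2-chloro-1,1-dimethoxyethane
Product: 8 methoxyacetylene, via sodium methoxyacetylide 7 (not isolated)
Conditions: NaNH2 (3 equiv), liq. NH3, –33 °C; sat. aq. NH4Cl, –60 °C; distilled into cold Et2O
Reagents that add atoms: none
Why: Twofold base-induced elimination (methanol, then HCl) from the chloroacetal gives acetylide 7, and cold protonation releases the volatile ynol ether, the standard route to alkoxyacetylenes.

**Step 4**
Reactants: 8 methoxyacetylene; 9 triethyl orthoformate
Product: 11 3,3-diethoxy-1-methoxyprop-1-yne, via methoxyethynylmagnesium bromide 10 (not isolated)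
Conditions: EtMgBr, Et2O, 0 °C → rt; then 9, toluene, 70 °C; H2O work-up
Reagents that add atoms: none
Why: Bodroux–Chichibabin-type substitution in which the alkynyl Grignard reagent 10 displaces one ethoxide of the orthoformate to give the propargylic acetal; a methyl ynol ether cannot lose an alkene thermally and so should tolerate the warming.

**Step 5**
Reactants: 5 benzyl (E)-5-diazo-3-methyl-4-oxopent-2-enoate; 11 3,3-diethoxy-1-methoxyprop-1-yne
Product: 16 benzyl 3-(diethoxymethyl)-2-hydroxy-4-methoxy-6-methylbenzoate, via vinylketene 12 (not isolated), via cyclobutenone 13 (not isolated), via dienylketene 14 (not isolated), via cyclohexadienone 15 (not isolated)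
Conditions: hν (254 nm, quartz), 11 (2 equiv), degassed ClCH2CH2Cl, rt; then 80 °C
Reagents that add atoms: none
Why: Photochemical Wolff rearrangement of 5 shifts the alkenyl group to the diazo carbon and gives vinylketene 12, whose carbonyl carbon is attacked by the nucleophilic, acetal-bearing carbon of ynol ether 11 in a (2+2) cycloaddition to the 4-alkenylcyclobutenone 13; on warming, 13 opens by four-electron electrocyclic cleavage to dienylketene 14, which closes to cyclohexadienone 15 and tautomerises to phenol 16. The closest known reaction type is the Danheiser benzannulation of α,β-unsaturated α'-diazoketones with alkoxy- or siloxyalkynes. Ring A is closed by thermal six-electron disrotatory electrocyclisation of 14, which joins the ketene carbon to the ester-bearing alkene carbon; together with the (2+2) step this forms both C–C bonds of the phenol carbon and the bond from the methoxy carbon to the ring CH. No stereocentre remains, because the sp3 carbons of 13 and 15 are lost on aromatisation. The step needs one regiochemistry in the (2+2) addition and an E alkene: the polarisation of the ynol ether (carbon remote from oxygen bonds to C=O, oxygen-bearing carbon bonds to the ketene CH) should secure the first, and the trans arrangement of ester and ketene in 12 should keep the ester oxygen from trapping the ketene as a pyranone. Opening of 13 is reversible, so the isomer with the alkenyl group turned inward should be drained by the cyclisation.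

**Step 6**
Reactants: 16 benzyl 3-(diethoxymethyl)-2-hydroxy-4-methoxy-6-methylbenzoate
Product: 17 3-(diethoxymethyl)-2-hydroxy-4-methoxy-6-methylbenzoic acid
Conditions: H2 (1 atm), 10% Pd/C, EtOAc, rt; used at once
Reagents that add atoms: none
Why: Hydrogenolysis of the benzyl ester under neutral conditions should free the hindered acid without hot hydroxide, which would endanger the acetal next to the phenol.

**Step 7**
Reactants: 18 3,5-dimethoxybenzaldehyde
Product: 19 2,6-dibromo-3,5-dimethoxybenzaldehyde
Conditions: Br2 (2.1 equiv), AcOH, rt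
Reagents that add atoms: bromine, BrBr
Why: Twofold electrophilic aromatic bromination in which each bromine enters ortho to one methoxy group and para to the other, leaving the crowded position between the two methoxy groups free and giving a symmetrical product.

**Step 8**
Reactants: 19 2,6-dibromo-3,5-dimethoxybenzaldehyde
Product: 20 2,4-dibromo-3-(dimethoxymethyl)-1,5-dimethoxybenzene
Conditions: HC(OMe)3, TsOH·H2O (cat.), MeOH, reflux
Reagents that add atoms: trimethyl orthoformate, COC(OC)OC
Why: Acid-catalysed acetalisation with the orthoformate as water scavenger masks the formyl group against the organolithium of the next step.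

**Step 9**
Reactants: 20 2,4-dibromo-3-(dimethoxymethyl)-1,5-dimethoxybenzene
Product: 23 4-bromo-3-hydroxy-5,7-dimethoxyisobenzofuran-1(3H)-one, via aryllithium 21 (not isolated), via lithium carboxylate 22 (not isolated)
Conditions: n-BuLi (1.05 equiv), THF, –78 °C; CO2, –78 °C → rt; then 2 M HCl, 1,4-dioxane, 70 °C
Reagents that add atoms: carbon dioxide, O=C=O; water, O
Why: Bromine–lithium exchange of one of the two equivalent bromines (aryllithium 21 has no ortho halogen and cannot form an aryne), carboxylation to 22 and acid hydrolysis of the acetal, after which the formyl acid closes to the racemic lactol of ring D by ring–chain tautomerism.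

**Step 10**
Reactants: 23 4-bromo-3-hydroxy-5,7-dimethoxyisobenzofuran-1(3H)-one
Product: 24 4-bromo-3,5,7-trihydroxyisobenzofuran-1(3H)-one
Conditions: BBr3 (5 equiv), CH2Cl2, –78 °C → rt; H2O, 0 °C
Reagents that add atoms: none
Why: Lewis-acid cleavage of both aryl methyl ethers with BBr3, which should leave the aryl bromide untouched and return the lactol on aqueous work-up.

**Step 11**
Reactants: 24 4-bromo-3,5,7-trihydroxyisobenzofuran-1(3H)-one; 25 (R)-1-phenylethanol
Product: 26 (3S)-4-bromo-5,7-dihydroxy-3-[(1R)-1-phenylethoxy]isobenzofuran-1(3H)-one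
Conditions: 25 (3 equiv), PPTS (10 mol %), 4 Å MS, 1,4-dioxane, 70 °C; separation of the C3 epimers by chromatography; the unwanted epimer is resubmitted to the same conditions
Reagents that add atoms: none
Why: Acid-catalysed pseudo-ester formation (acetal exchange at the lactol carbon through an oxocarbenium ion) should give both C3 epimers without facial control; the (3S) acetal 26 is separated from the unwanted (3R) epimer, which re-equilibrates through the same oxocarbenium ion when returned to the reaction conditions, so the stereocentre is set by resolution against enantiopure 25 and its configuration is to be confirmed by X-ray analysis with bromine as heavy atom.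

**Step 12**
Reactants: 17 3-(diethoxymethyl)-2-hydroxy-4-methoxy-6-methylbenzoic acid; 26 (3S)-4-bromo-5,7-dihydroxy-3-[(1R)-1-phenylethoxy]isobenzofuran-1(3H)-one
Product: 27 (3S)-4-bromo-7-hydroxy-1-oxo-3-[(1R)-1-phenylethoxy]-1,3-dihydroisobenzofuran-5-yl 3-(diethoxymethyl)-2-hydroxy-4-methoxy-6-methylbenzoate
Conditions: DCC (1.2 equiv), DMAP (5 mol %), CH2Cl2, 0 °C → rt
Reagents that add atoms: none
Why: Steglich esterification in which the C5 hydroxyl (para to the lactone carbonyl, not hydrogen-bonded) should be acylated in preference to the C7 hydroxyl that is hydrogen-bonded to the lactone carbonyl, the selectivity on which depside syntheses from 2,4-dihydroxybenzoates rest.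

**Step 13**
Reactants: 27 the depside of step 12
Product: 28 (3S)-7-(benzyloxy)-4-bromo-1-oxo-3-[(1R)-1-phenylethoxy]-1,3-dihydroisobenzofuran-5-yl 3-(diethoxymethyl)-2-hydroxy-4-methoxy-6-methylbenzoate
Conditions: BnOH, PPh3, DIAD, THF, 0 °C → rt
Reagents that add atoms: benzyl alcohol, OCc1ccccc1
Why: Mitsunobu etherification under neutral conditions should benzylate the more acidic and less hindered C7 phenol of ring B and leave the ring A phenol, which is flanked by the ester and the acetal and is needed for ring closure.

**Step 14**
Reactants: 28 the benzylated depside of step 13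
Product: 29 (1S)-4-(benzyloxy)-11-(diethoxymethyl)-10-methoxy-8-methyl-1-[(1R)-1-phenylethoxy]-1H-isobenzofuro[4,5-b][1,4]benzodioxepine-3,7-dione
Conditions: CuI (20 mol %), N,N-dimethylglycine (40 mol %), Cs2CO3 (2 equiv), 1,4-dioxane (0.01 M), 90 °C
Reagents that add atoms: none
Why: Intramolecular Ullmann diaryl ether synthesis: the ester holds the ring A phenoxide next to the C–Br bond, so copper-catalysed O-arylation should close the seven-membered ring C at high dilution, while the benzyl ether keeps a para-phenoxide from deactivating the bromide and the acetal keeps the phenoxide nucleophilic.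

**Step 15**
Reactants: 29 the depsidone acetal of step 14
Product: 30 (1S)-4-(benzyloxy)-10-methoxy-8-methyl-3,7-dioxo-1-[(1R)-1-phenylethoxy]-1,3-dihydro-7H-isobenzofuro[4,5-b][1,4]benzodioxepine-11-carbaldehyde
Conditions: PPTS (20 mol %), acetone–H2O (10:1), rt
Reagents that add atoms: water, O
Why: Mild acid hydrolysis of the electron-rich benzaldehyde diethyl acetal, which ionises far more readily than the lactone-type acetal at C1 whose oxocarbenium ion is destabilised by the acyl oxygen, so the stereocentre should stay untouched.

**Step 16**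
Reactants: 30 the aldehyde of step 15
Product: 31 (1S)-1,4-dihydroxy-10-methoxy-8-methyl-3,7-dioxo-1,3-dihydro-7H-isobenzofuro[4,5-b][1,4]benzodioxepine-11-carbaldehyde (CNP0216483.1)
Conditions: H2 (1 atm), 10% Pd/C, EtOAc, rt
Reagents that add atoms: none
Why: Catalytic hydrogenolysis cleaves the two benzylic C–O bonds (benzyl ether and 1-phenylethyl acetal) under neutral aprotic conditions and breaks no bond at the lactol carbon, so the S configuration should be retained, while the hindered formyl group between two ortho oxygens should be reduced much more slowly.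

**Compound list**
1 | butane-2,3-dione | CC(=O)C(C)=O | starting material
2 | benzyl (triphenylphosphoranylidene)acetate | O=C(C=P(c1ccccc1)(c1ccccc1)c1ccccc1)OCc1ccccc1 | starting material
3 | benzyl (E)-3-methyl-4-oxopent-2-enoate | CC(=O)/C(C)=C/C(=O)OCc1ccccc1 | intermediate
4 | benzyl (E)-7,7,7-trifluoro-3-methyl-4,6-dioxohept-2-enoate | O=C(CC(=O)C(F)(F)F)/C(C)=C/C(=O)OCc1ccccc1 | intermediate
5 | benzyl (E)-5-diazo-3-methyl-4-oxopent-2-enoate | [N-]=[N+]=CC(=O)/C(C)=C/C(=O)OCc1ccccc1 | intermediate
6 | 2-chloro-1,1-dimethoxyethane (chloroacetaldehyde dimethyl acetal) | COC(CCl)OC | starting material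
7 | sodium methoxyacetylide | COC#[C-].[Na+] | intermediate
8 | methoxyacetylene | COC#C | intermediate
9 | triethyl orthoformate | CCOC(OCC)OCC | starting material
10 | (methoxyethynyl)magnesium bromide | COC#C[Mg]Br | intermediate
11 | 3,3-diethoxy-1-methoxyprop-1-yne | COC#CC(OCC)OCC | intermediate
12 | benzyl (E)-3-methyl-5-oxopenta-2,4-dienoate (vinylketene) | O=C=C/C(C)=C/C(=O)OCc1ccccc1 | intermediate
13 | benzyl (E)-3-[3-(diethoxymethyl)-2-methoxy-4-oxocyclobut-2-en-1-yl]but-2-enoate (racemic) | CCOC(OCC)C1=C(OC)C(/C(C)=C/C(=O)OCc2ccccc2)C1=O | intermediate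
14 | benzyl (2E,4E)-6-(diethoxymethyl)-5-methoxy-3-methyl-7-oxohepta-2,4,6-trienoate (dienylketene) | CCOC(OCC)C(=C=O)/C(OC)=C\C(C)=C\C(=O)OCc1ccccc1 | intermediate
15 | benzyl 3-(diethoxymethyl)-4-methoxy-6-methyl-2-oxocyclohexa-3,5-diene-1-carboxylate (racemic) | CCOC(OCC)C1=C(OC)C=C(C)C(C(=O)OCc2ccccc2)C1=O | intermediate
16 | benzyl 3-(diethoxymethyl)-2-hydroxy-4-methoxy-6-methylbenzoate | CCOC(OCC)c1c(OC)cc(C)c(C(=O)OCc2ccccc2)c1O | intermediate
17 | 3-(diethoxymethyl)-2-hydroxy-4-methoxy-6-methylbenzoic acid | CCOC(OCC)c1c(OC)cc(C)c(C(=O)O)c1O | intermediate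
18 | 3,5-dimethoxybenzaldehyde | COc1cc(OC)cc(C=O)c1 | starting material
19 | 2,6-dibromo-3,5-dimethoxybenzaldehyde | COc1cc(OC)c(Br)c(C=O)c1Br | intermediate
20 | 2,4-dibromo-3-(dimethoxymethyl)-1,5-dimethoxybenzene | COc1cc(OC)c(Br)c(C(OC)OC)c1Br | intermediate
21 | [3-bromo-2-(dimethoxymethyl)-4,6-dimethoxyphenyl]lithium | [Li]c1c(OC)cc(OC)c(Br)c1C(OC)OC | intermediate
22 | lithium 3-bromo-2-(dimethoxymethyl)-4,6-dimethoxybenzoate | [Li+].[O-]C(=O)c1c(OC)cc(OC)c(Br)c1C(OC)OC | intermediate
23 | 4-bromo-3-hydroxy-5,7-dimethoxyisobenzofuran-1(3H)-one (racemic) | COc1cc(OC)c2C(=O)OC(O)c2c1Br | intermediate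
24 | 4-bromo-3,5,7-trihydroxyisobenzofuran-1(3H)-one (racemic) | O=C1OC(O)c2c(Br)c(O)cc(O)c12 | intermediate
25 | (R)-1-phenylethanol | C[C@@H](O)c1ccccc1 | starting material
26 | (3S)-4-bromo-5,7-dihydroxy-3-[(1R)-1-phenylethoxy]isobenzofuran-1(3H)-one | O=C1O[C@H](O[C@H](C)c2ccccc2)c2c(Br)c(O)cc(O)c12 | intermediate
27 | (3S)-4-bromo-7-hydroxy-1-oxo-3-[(1R)-1-phenylethoxy]-1,3-dihydroisobenzofuran-5-yl 3-(diethoxymethyl)-2-hydroxy-4-methoxy-6-methylbenzoate | CCOC(OCC)c1c(OC)cc(C)c(C(=O)Oc2cc(O)c3C(=O)O[C@H](O[C@H](C)c4ccccc4)c3c2Br)c1O | intermediate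
28 | (3S)-7-(benzyloxy)-4-bromo-1-oxo-3-[(1R)-1-phenylethoxy]-1,3-dihydroisobenzofuran-5-yl 3-(diethoxymethyl)-2-hydroxy-4-methoxy-6-methylbenzoate | CCOC(OCC)c1c(OC)cc(C)c(C(=O)Oc2cc(OCc5ccccc5)c3C(=O)O[C@H](O[C@H](C)c4ccccc4)c3c2Br)c1O | intermediate
29 | (1S)-4-(benzyloxy)-11-(diethoxymethyl)-10-methoxy-8-methyl-1-[(1R)-1-phenylethoxy]-1H-isobenzofuro[4,5-b][1,4]benzodioxepine-3,7-dione | COc1cc(C)c2c(c1C(OCC)OCC)Oc1c(cc(OCc4ccccc4)c3c1[C@@H](O[C@H](C)c5ccccc5)OC3=O)OC2=O | intermediate
30 | (1S)-4-(benzyloxy)-10-methoxy-8-methyl-3,7-dioxo-1-[(1R)-1-phenylethoxy]-1,3-dihydro-7H-isobenzofuro[4,5-b][1,4]benzodioxepine-11-carbaldehyde | COc1cc(C)c2c(c1C=O)Oc1c(cc(OCc4ccccc4)c3c1[C@@H](O[C@H](C)c5ccccc5)OC3=O)OC2=O | intermediate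
31 | (1S)-1,4-dihydroxy-10-methoxy-8-methyl-3,7-dioxo-1,3-dihydro-7H-isobenzofuro[4,5-b][1,4]benzodioxepine-11-carbaldehyde | COc1cc(C)c2c(c1C=O)Oc1c(cc(O)c3c1[C@@H](O)OC3=O)OC2=O | target

**Step count**
Total: 16 steps. Longest linear sequence: 10 steps (steps 7–16, from 3,5-dimethoxybenzaldehyde).

**Steps most likely to fail**

Step 14 (closure of ring C). The risk is that, before copper inserts into the hindered, electron-rich C–Br bond, the ring A phenoxide attacks the ester-bearing carbon of ring B (Smiles-type aryl migration) or the aryl ester is cleaved by transacylation. The fallback sets out from 28: Miyaura borylation (Pd(dppf)Cl2, B2pin2, KOAc, 1,4-dioxane, 80 °C) would give the aryl pinacol boronate F1, and a Chan–Lam oxidative etherification (Cu(OAc)2, pyridine, 4 Å MS, air, CH2Cl2, rt) would then close ring C at room temperature with only a weak base. The route is rejoined at 29.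

Step 5 (benzannulation). The risk is photoisomerisation of the E enoate at 254 nm followed by capture of the ketene by the now cis ester oxygen, or a slow (2+2) addition of the acetal-substituted ynol ether that lets the ketene dimerise or acylate the phenol as it forms. The fallback builds the substitution pattern on a preformed arene and uses no numbered compound of the route as its point of departure: commercial 2-hydroxy-4-methoxy-6-methylbenzoic acid F2 replaces 5 and 11. Alkylation of its carboxylate (BnBr, KHCO3, DMF) would give benzyl 2-hydroxy-4-methoxy-6-methylbenzoate F3. Magnesium-mediated ortho-formylation of the phenol (MgCl2, Et3N, paraformaldehyde, MeCN, reflux) would give benzyl 3-formyl-2-hydroxy-4-methoxy-6-methylbenzoate F4, and acetalisation (HC(OEt)3, EtOH, PPTS) would return to the route at 16.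

Step 13 (benzylation of one of two hydrogen-bonded phenols). The risk is loss of site selectivity, with the ring A phenol etherified as well or instead, which would block the ring closure. The fallback sets out from 26 and differentiates the ring B phenols before the ester is made. Silylation of the non-chelated C5 hydroxyl (TBSCl, imidazole, DMF, 0 °C) would give the 5-O-silyl ether F5. Mitsunobu benzylation of the remaining C7 phenol (BnOH, PPh3, DIAD, THF) would give the 7-O-benzyl 5-O-silyl ether F6, and buffered fluoride (TBAF, AcOH, THF, 0 °C) would give the 7-O-benzyl 5-hydroxy lactone F7. Steglich esterification of F7 with 17 (DCC, DMAP, CH2Cl2) rejoins the route at 28 and bypasses 27.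

**Further compounds**
F1 | step 14 | (3S)-7-(benzyloxy)-1-oxo-3-[(1R)-1-phenylethoxy]-4-(4,4,5,5-tetramethyl-1,3,2-dioxaborolan-2-yl)-1,3-dihydroisobenzofuran-5-yl 3-(diethoxymethyl)-2-hydroxy-4-methoxy-6-methylbenzoate | CCOC(OCC)c1c(OC)cc(C)c(C(=O)Oc2cc(OCc5ccccc5)c3C(=O)O[C@H](O[C@H](C)c4ccccc4)c3c2B6OC(C)(C)C(C)(C)O6)c1O
F2 | step 5 | 2-hydroxy-4-methoxy-6-methylbenzoic acid | COc1cc(C)c(C(=O)O)c(O)c1
F3 | step 5 | benzyl 2-hydroxy-4-methoxy-6-methylbenzoate | COc1cc(C)c(C(=O)OCc2ccccc2)c(O)c1
F4 | step 5 | benzyl 3-formyl-2-hydroxy-4-methoxy-6-methylbenzoate | COc1cc(C)c(C(=O)OCc2ccccc2)c(O)c1C=O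
F5 | step 13 | (3S)-4-bromo-5-[(tert-butyldimethylsilyl)oxy]-7-hydroxy-3-[(1R)-1-phenylethoxy]isobenzofuran-1(3H)-one | O=C1O[C@H](O[C@H](C)c2ccccc2)c2c(Br)c(O[Si](C)(C)C(C)(C)C)cc(O)c12
F6 | step 13 | (3S)-7-(benzyloxy)-4-bromo-5-[(tert-butyldimethylsilyl)oxy]-3-[(1R)-1-phenylethoxy]isobenzofuran-1(3H)-one | O=C1O[C@H](O[C@H](C)c2ccccc2)c2c(Br)c(O[Si](C)(C)C(C)(C)C)cc(OCc3ccccc3)c12
F7 | step 13 | (3S)-7-(benzyloxy)-4-bromo-5-hydroxy-3-[(1R)-1-phenylethoxy]isobenzofuran-1(3H)-one | O=C1O[C@H](O[C@H](C)c2ccccc2)c2c(Br)c(O)cc(OCc3ccccc3)c12
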